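**Retrosynthetic overview**
1. Target ⇒ removal of four aryl silyl ethers ⇒ Knoevenagel cut of the C5=CH bond into a left 7‑acyloxy‑6,8‑dione and a right dienal.
2. Both halves ⇒ trans‑6‑chloro‑7‑aroyloxy esters (left: Kornblum oxidation to C6=O; right: Woodward hydrolysis with acyl shift to the cis 6‑ester/7‑ol) ⇒ 6,7‑epoxy‑1H‑isochromen‑8‑ones + protected orsellinoyl chloride.
3. Pyran ring of each half ⇒ Au‑catalysed 6‑endo O–C3 closure, then DDQ dehydrogenation, of a 2‑(hydroxymethyl)‑3‑alkynyl epoxycyclohexanone.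
4. C4a–C4 bond ⇒ blue‑light dealkenylative alkynylation of the isopropenyl group of a carvone epoxide aldol with an enynyl sulfone (key step).
5. Ring order: carbocycle bought as (S)‑ and (R)‑carvone (C7 and C7′ from the trans epoxidation, C6′ by double inversion) → epoxide → pyran ring → union of the two bicycles.

Assumption: (E)‑pent‑2‑en‑4‑yn‑1‑ol, orsellinic acid and both carvone enantiomers are bought; bicyclic compounds carry isochromene numbering (C1, C3–C8, C4a, C8a).

**Step 1**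
Reactants: 1 (E)-pent-2-en-4-yn-1-ol
Product: 3 (E)-5-(4-methylbenzenesulfonyl)pent-2-en-4-yn-1-ol, via iodovinyl sulfone 2 (not isolated)
Conditions: TolSO2Na, I2, EtOAc/H2O, rt, room light; then K2CO3, acetone, 50 °C
Reagents that add atoms: sodium 4-methylbenzenesulfinate, Cc1ccc(cc1)S(=O)[O-].[Na+]
Why: Tosyl iodide formed in the flask adds across the terminal alkyne by a radical chain (iodosulfonylation) and base then removes HI to give the acetylenic sulfone, leaving the (E)-alkene untouched.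

**Step 2**
Reactants: 3 (E)-5-(4-methylbenzenesulfonyl)pent-2-en-4-yn-1-ol
Product: 4 (E)-5-(4-methylbenzenesulfonyl)pent-2-en-4-yn-1-yl acetate
Conditions: Ac2O, Sc(OTf)3 (1 mol %), MeCN, 0 °C
Reagents that add atoms: acetic anhydride, CC(=O)OC(C)=O
Why: Lewis-acid-catalysed acetylation of the primary alcohol, run amine-free so that nothing adds to the electrophilic alkynyl sulfone.

**Step 3**
Reactants: 5 orsellinic acid
Product: 6 tert-butyldimethylsilyl 2,4-bis(tert-butyldimethylsilyloxy)-6-methylbenzoate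
Conditions: TBSCl (3.5 equiv), imidazole, DMF, rt
Reagents that add atoms: tert-butyldimethylsilyl chloride, CC(C)(C)[Si](C)(C)Cl
Why: Exhaustive imidazole-mediated silylation covers both phenols and the acid.

**Step 4**
Reactants: 6 tert-butyldimethylsilyl 2,4-bis(tert-butyldimethylsilyloxy)-6-methylbenzoate
Product: 7 2,4-bis(tert-butyldimethylsilyloxy)-6-methylbenzoyl chloride
Conditions: (COCl)2, DMF (cat.), CH2Cl2, 0 °C → rt
Reagents that add atoms: oxalyl chloride, O=C(Cl)C(=O)Cl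
Why: Silyl esters are converted directly into acid chlorides by the Vilsmeier reagent under neutral conditions (Wissner method), so the aryl silyl ethers survive.

**Step 5**
Reactants: 8 (S)-(+)-carvone
Product: 9 (1S,4S,6S)-1-methyl-4-(prop-1-en-2-yl)-7-oxabicyclo[4.1.0]heptan-2-one
Conditions: 30 % H2O2, NaOH (cat.), MeOH, 0 °C
Reagents that add atoms: hydrogen peroxide, OO
Why: Weitz–Scheffer epoxidation attacks only the enone and anti to the isopropenyl group, so the bought stereocentre sets the future C7 (and the C6 oxygen face).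

**Step 6**
Reactants: 9 (1S,4S,6S)-1-methyl-4-(prop-1-en-2-yl)-7-oxabicyclo[4.1.0]heptan-2-one
Product: 10 (1S,3S,4S,6S)-3-(hydroxymethyl)-1-methyl-4-(prop-1-en-2-yl)-7-oxabicyclo[4.1.0]heptan-2-one
Conditions: LDA, THF, −78 °C; CH2O (g); AcOH
Reagents that add atoms: formaldehyde, C=O
Why: The only enolisable position (the future C8a) forms the lithium enolate, whose aldol addition to monomeric formaldehyde occurs anti to the neighbouring isopropenyl group.

**Step 7**
Reactants: 10 (1S,3S,4S,6S)-3-(hydroxymethyl)-1-methyl-4-(prop-1-en-2-yl)-7-oxabicyclo[4.1.0]heptan-2-one; 4 (E)-5-(4-methylbenzenesulfonyl)pent-2-en-4-yn-1-yl acetate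
Product: 12 (E)-5-[(1S,3S,4S,6S)-3-(hydroxymethyl)-1-methyl-2-oxo-7-oxabicyclo[4.1.0]heptan-4-yl]pent-2-en-4-yn-1-yl acetate, via methoxy hydroperoxide 11 (not isolated)
Conditions: O3, CH2Cl2/MeOH 1:1, −78 °C; N2 purge; then 4 (2 equiv), fac-Ir(ppy)3 (1 mol %), Hantzsch ester (1.5 equiv), 450 nm LEDs, 0 °C → rt
Reagents that add atoms: none
Why: Proposed new method: ozonolysis in methanol turns the isopropenyl group into α-methoxy hydroperoxide 11, whose O–O bond is reduced by excited fac-Ir(ppy)3 (about −1.7 V) under blue light; the alkoxyl radical loses methyl acetate by β-scission, and the secondary ring radical adds to the sulfonyl-bearing alkyne carbon of 4 and expels TolSO2• (reduced to sulfinate while the Hantzsch ester returns Ir(IV) to Ir(III)), forming the C4a–C4 bond anti to the CH2OH group (this centre becomes sp2 in step 8, so its configuration is immaterial); the closest known reactions are the thermal Fe(II)/ascorbate dealkenylative alkynylation of such hydroperoxides and the photoredox alkynylation of alkyl radicals from N-acyloxyphthalimides with alkynyl sulfones.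

**Step 8**
Reactants: 12 (E)-5-[(1S,3S,4S,6S)-3-(hydroxymethyl)-1-methyl-2-oxo-7-oxabicyclo[4.1.0]heptan-4-yl]pent-2-en-4-yn-1-yl acetate
Product: 14 (E)-3-[(6S,7S)-6,7-epoxy-7-methyl-8-oxo-5,6,7,8-tetrahydro-1H-isochromen-3-yl]prop-2-en-1-yl acetate, via cyclised ketone 13 (not isolated)
Conditions: (JohnPhos)Au(MeCN)SbF6 (3 mol %), CH2Cl2, rt; then DDQ (1.1 equiv), 0 °C
Reagents that add atoms: none
Why: Gold(I)-catalysed hydroalkoxylation closes the pyran 6-endo-dig at the alkenyl-substituted (cation-stabilising) alkyne carbon, and DDQ then abstracts the doubly activated H-4a as hydride so that loss of the α-keto H-8a places the C4a=C8a bond in conjugation with C8=O.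

**Step 9**
Reactants: 14 (E)-3-[(6S,7S)-6,7-epoxy-7-methyl-8-oxo-5,6,7,8-tetrahydro-1H-isochromen-3-yl]prop-2-en-1-yl acetate; 7 2,4-bis(tert-butyldimethylsilyloxy)-6-methylbenzoyl chloride
Product: 15 (6R,7R)-3-[(E)-3-acetoxyprop-1-en-1-yl]-6-chloro-7-methyl-8-oxo-5,6,7,8-tetrahydro-1H-isochromen-7-yl 2,4-bis(tert-butyldimethylsilyloxy)-6-methylbenzoate
Conditions: 7 (1.3 equiv), ZnCl2 (15 mol %), CH2Cl2, −20 → 0 °C
Reagents that add atoms: none
Why: Lewis-acid-catalysed addition of an acyl chloride across an epoxide: the acylium ion of the hindered aroyl chloride acylates the epoxide oxygen and chloride opens the ring at the less hindered C6 with inversion, so the C7–O bond is never broken (C7 keeps the carvone-derived configuration) and the tertiary ester is made without acylating a tertiary alcohol.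

**Step 10**
Reactants: 15 (6R,7R)-3-[(E)-3-acetoxyprop-1-en-1-yl]-6-chloro-7-methyl-8-oxo-5,6,7,8-tetrahydro-1H-isochromen-7-yl 2,4-bis(tert-butyldimethylsilyloxy)-6-methylbenzoate
Product: 17 (7S)-3-[(E)-3-acetoxyprop-1-en-1-yl]-7-methyl-6,8-dioxo-5,6,7,8-tetrahydro-1H-isochromen-7-yl 2,4-bis(tert-butyldimethylsilyloxy)-6-methylbenzoate, via alkoxysulfonium triflate 16 (not isolated)
Conditions: AgOTf (1.3 equiv), DMSO/CH2Cl2 1:1, rt, dark; then Et3N, 0 °C
Reagents that add atoms: dimethyl sulfoxide, CS(C)=O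
Why: Ganem–Kornblum oxidation: silver removes chloride with anchimeric help from the trans ester, DMSO attacks C6 of the dioxolanylium ion to give 16, and triethylamine triggers the ylide collapse to the C6 ketone, leaving the quaternary 7S centre untouched.

**Step 11**
Reactants: 18 (R)-(−)-carvone
Product: 19 (1R,4R,6R)-1-methyl-4-(prop-1-en-2-yl)-7-oxabicyclo[4.1.0]heptan-2-one
Conditions: 30 % H2O2, NaOH (cat.), MeOH, 0 °C
Reagents that add atoms: hydrogen peroxide, OO
Why: Weitz–Scheffer epoxidation anti to the isopropenyl group, as in step 5, sets the future C7′ (R) from the bought stereocentre.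

**Step 12**
Reactants: 19 (1R,4R,6R)-1-methyl-4-(prop-1-en-2-yl)-7-oxabicyclo[4.1.0]heptan-2-one
Product: 20 (1R,3R,4R,6R)-3-(hydroxymethyl)-1-methyl-4-(prop-1-en-2-yl)-7-oxabicyclo[4.1.0]heptan-2-one
Conditions: LDA, THF, −78 °C; CH2O (g); AcOH
Reagents that add atoms: formaldehyde, C=O
Why: Regiospecific lithium enolate aldol with formaldehyde, anti to the isopropenyl group, as in step 6.

**Step 13**
Reactants: 20 (1R,3R,4R,6R)-3-(hydroxymethyl)-1-methyl-4-(prop-1-en-2-yl)-7-oxabicyclo[4.1.0]heptan-2-one; 3 (E)-5-(4-methylbenzenesulfonyl)pent-2-en-4-yn-1-ol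
Product: 22 (1R,3R,4R,6R)-3-(hydroxymethyl)-4-[(E)-5-hydroxypent-3-en-1-yn-1-yl]-1-methyl-7-oxabicyclo[4.1.0]heptan-2-one, via methoxy hydroperoxide 21 (not isolated)
Conditions: O3, CH2Cl2/MeOH 1:1, −78 °C; N2 purge; then 3 (2 equiv), fac-Ir(ppy)3 (1 mol %), Hantzsch ester (1.5 equiv), 450 nm LEDs, 0 °C → rt
Reagents that add atoms: none
Why: Proposed new method: the same blue-light dealkenylative alkynylation as in step 7 (photoreduction of the ozonolysis-derived α-methoxy hydroperoxide, β-scission with loss of methyl acetate, trapping of the ring radical by the alkynyl sulfone with loss of TolSO2•), here with the free-hydroxyl sulfone, which radical conditions tolerate; the closest known reactions are the thermal Fe(II)/ascorbate dealkenylative alkynylation and photoredox alkynylations of alkyl radicals with alkynyl sulfones.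

**Step 14**
Reactants: 22 (1R,3R,4R,6R)-3-(hydroxymethyl)-4-[(E)-5-hydroxypent-3-en-1-yn-1-yl]-1-methyl-7-oxabicyclo[4.1.0]heptan-2-one
Product: 25 (E)-3-[(6R,7R)-6,7-epoxy-7-methyl-8-oxo-5,6,7,8-tetrahydro-1H-isochromen-3-yl]prop-2-enal, via cyclised ketone 23 (not isolated), via dienyl alcohol 24 (not isolated)
Conditions: (JohnPhos)Au(MeCN)SbF6 (3 mol %), CH2Cl2, rt; then DDQ (1.1 equiv), 0 °C; then MnO2 (15 equiv), rt
Reagents that add atoms: none
Why: Gold-catalysed 6-endo-dig hydroalkoxylation (the E-allylic alcohol cannot reach the alkyne) and DDQ dehydrogenation as in step 8, followed in the same flask by chemoselective MnO2 oxidation of the dienylic alcohol to the enal needed for the union.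

**Step 15**
Reactants: 25 (E)-3-[(6R,7R)-6,7-epoxy-7-methyl-8-oxo-5,6,7,8-tetrahydro-1H-isochromen-3-yl]prop-2-enal; 7 2,4-bis(tert-butyldimethylsilyloxy)-6-methylbenzoyl chloride
Product: 26 (6S,7S)-6-chloro-7-methyl-8-oxo-3-[(E)-3-oxoprop-1-en-1-yl]-5,6,7,8-tetrahydro-1H-isochromen-7-yl 2,4-bis(tert-butyldimethylsilyloxy)-6-methylbenzoate
Conditions: 7 (2 equiv), ZnCl2 (15 mol %), CH2Cl2, −20 → 0 °C
Reagents that add atoms: none
Why: Lewis-acid-catalysed acyl chloride–epoxide opening as in step 9 (O-acylation, chloride attack at C6 with inversion, C7′–O retained); any chloroalkyl ester formed reversibly at the aldehyde reverts on aqueous work-up.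

**Step 16**
Reactants: 26 (6S,7S)-6-chloro-7-methyl-8-oxo-3-[(E)-3-oxoprop-1-en-1-yl]-5,6,7,8-tetrahydro-1H-isochromen-7-yl 2,4-bis(tert-butyldimethylsilyloxy)-6-methylbenzoate
Product: 27 (6R,7R)-7-hydroxy-7-methyl-8-oxo-3-[(E)-3-oxoprop-1-en-1-yl]-5,6,7,8-tetrahydro-1H-isochromen-6-yl 2,4-bis(tert-butyldimethylsilyloxy)-6-methylbenzoate
Conditions: AgOTf (1.3 equiv), acetone/H2O 20:1, 0 °C → rt; NaHCO3 work-up
Reagents that add atoms: water, O
Why: Woodward–Prévost-type hydrolysis: silver-assisted loss of chloride with participation of the trans 7-O-aroyl group gives a cis-fused dioxolanylium ion, water adds at its carbenium carbon, and the hemiorthoester collapses under the liberated acid to the less congested secondary ester, so C6′ is R and cis to the free 7′-OH (two inversions from the carvone-derived epoxide).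

**Step 17**
Reactants: 17 (7S)-3-[(E)-3-acetoxyprop-1-en-1-yl]-7-methyl-6,8-dioxo-5,6,7,8-tetrahydro-1H-isochromen-7-yl 2,4-bis(tert-butyldimethylsilyloxy)-6-methylbenzoate; 27 (6R,7R)-7-hydroxy-7-methyl-8-oxo-3-[(E)-3-oxoprop-1-en-1-yl]-5,6,7,8-tetrahydro-1H-isochromen-6-yl 2,4-bis(tert-butyldimethylsilyloxy)-6-methylbenzoate
Product: 28 tetrakis(tert-butyldimethylsilyl) ether of CNP0283591.2
Conditions: ethylenediammonium diacetate (10 mol %), 4 Å MS, CH2Cl2, rt
Reagents that add atoms: none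
Why: Amine-salt-catalysed Knoevenagel condensation of the doubly activated C5 methylene of 17 (α to C6=O, vinylogous to C8=O) with the enal of 27; the new exocyclic alkene can equilibrate (reversible oxa-6π closure and iminium addition) to the Z isomer with the chain syn to C6=O and away from H-4, and no stereocentre is formed or touched.

**Step 18**
Reactants: 28 tetrakis(tert-butyldimethylsilyl) ether of CNP0283591.2
Product: 29 CNP0283591.2
Conditions: TBAF (4.4 equiv), AcOH (5 equiv), THF, 0 °C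
Reagents that add atoms: none
Why: Acetic-acid-buffered fluoride cleaves the four aryl silyl ethers while the allylic acetate, the hindered aryl esters and the polyenone are left alone.

**Compound list**
1 | (E)-pent-2-en-4-yn-1-ol | OC/C=C/C#C | starting material
2 | (2E,4E)-4-iodo-5-(4-methylbenzenesulfonyl)penta-2,4-dien-1-ol | OC/C=C/C(I)=C\S(=O)(=O)c1ccc(C)cc1 | intermediate (not isolated)
3 | (E)-5-(4-methylbenzenesulfonyl)pent-2-en-4-yn-1-ol | OC/C=C/C#CS(=O)(=O)c1ccc(C)cc1 | intermediate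
4 | (E)-5-(4-methylbenzenesulfonyl)pent-2-en-4-yn-1-yl acetate | CC(=O)OC/C=C/C#CS(=O)(=O)c1ccc(C)cc1 | intermediate
5 | orsellinic acid (2,4-dihydroxy-6-methylbenzoic acid) | Cc1cc(O)cc(O)c1C(=O)O | starting material
6 | tert-butyldimethylsilyl 2,4-bis(tert-butyldimethylsilyloxy)-6-methylbenzoate | Cc1cc(O[Si](C)(C)C(C)(C)C)cc(O[Si](C)(C)C(C)(C)C)c1C(=O)O[Si](C)(C)C(C)(C)C | intermediate
7 | 2,4-bis(tert-butyldimethylsilyloxy)-6-methylbenzoyl chloride | Cc1cc(O[Si](C)(C)C(C)(C)C)cc(O[Si](C)(C)C(C)(C)C)c1C(=O)Cl | intermediate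
8 | (S)-(+)-carvone | CC1=CC[C@@H](CC1=O)C(C)=C | starting material
9 | (1S,4S,6S)-1-methyl-4-(prop-1-en-2-yl)-7-oxabicyclo[4.1.0]heptan-2-one (epoxide trans to isopropenyl) | O=C1[C@@]2(C)O[C@H]2C[C@H](C(C)=C)C1 | intermediate
10 | (1S,3S,4S,6S)-3-(hydroxymethyl)-1-methyl-4-(prop-1-en-2-yl)-7-oxabicyclo[4.1.0]heptan-2-one (CH2OH trans to isopropenyl) | O=C1[C@@]2(C)O[C@H]2C[C@H](C(C)=C)[C@H]1CO | intermediate
11 | 4-(1-hydroperoxy-1-methoxyethyl) analogue of 10 (both epimers at the peroxy carbon) | O=C1[C@@]2(C)O[C@H]2C[C@H](C(C)(OC)OO)[C@H]1CO | intermediate (not isolated)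
12 | (E)-5-[(1S,3S,4S,6S)-3-(hydroxymethyl)-1-methyl-2-oxo-7-oxabicyclo[4.1.0]heptan-4-yl]pent-2-en-4-yn-1-yl acetate (major C4 epimer drawn) | O=C1[C@@]2(C)O[C@H]2C[C@H](C#C/C=C/COC(C)=O)[C@H]1CO | intermediate
13 | (E)-3-[(6S,7S)-6,7-epoxy-7-methyl-8-oxo-4a,5,6,7,8,8a-hexahydro-1H-isochromen-3-yl]prop-2-en-1-yl acetate (H-4a and H-8a trans, as in 12) | CC(=O)OC/C=C/C1=C[C@@H]2[C@@H](CO1)C(=O)[C@@]3(C)O[C@H]3C2 | intermediate (not isolated)
14 | (E)-3-[(6S,7S)-6,7-epoxy-7-methyl-8-oxo-5,6,7,8-tetrahydro-1H-isochromen-3-yl]prop-2-en-1-yl acetate | CC(=O)OC/C=C/C1=CC2=C(CO1)C(=O)[C@@]3(C)O[C@H]3C2 | intermediate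
15 | (6R,7R)-3-[(E)-3-acetoxyprop-1-en-1-yl]-6-chloro-7-methyl-8-oxo-5,6,7,8-tetrahydro-1H-isochromen-7-yl 2,4-bis(tert-butyldimethylsilyloxy)-6-methylbenzoate (Cl trans to the ester) | CC(=O)OC/C=C/C1=CC2=C(CO1)C(=O)[C@@](C)(OC(=O)c1c(C)cc(O[Si](C)(C)C(C)(C)C)cc1O[Si](C)(C)C(C)(C)C)[C@H](Cl)C2 | intermediate
16 | 6-[(dimethylsulfonio)oxy] analogue of 15 (sulfonium oxygen in place of Cl, trans to the 7-ester), triflate salt | CC(=O)OC/C=C/C1=CC2=C(CO1)C(=O)[C@@](C)(OC(=O)c1c(C)cc(O[Si](C)(C)C(C)(C)C)cc1O[Si](C)(C)C(C)(C)C)[C@H](O[S+](C)C)C2.[O-]S(=O)(=O)C(F)(F)F | intermediate (not isolated)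
17 | (7S)-3-[(E)-3-acetoxyprop-1-en-1-yl]-7-methyl-6,8-dioxo-5,6,7,8-tetrahydro-1H-isochromen-7-yl 2,4-bis(tert-butyldimethylsilyloxy)-6-methylbenzoate | CC(=O)OC/C=C/C1=CC2=C(CO1)C(=O)[C@@](C)(OC(=O)c1c(C)cc(O[Si](C)(C)C(C)(C)C)cc1O[Si](C)(C)C(C)(C)C)C(=O)C2 | intermediate
18 | (R)-(−)-carvone | CC1=CC[C@H](CC1=O)C(C)=C | starting material
19 | (1R,4R,6R)-1-methyl-4-(prop-1-en-2-yl)-7-oxabicyclo[4.1.0]heptan-2-one | O=C1[C@]2(C)O[C@@H]2C[C@@H](C(C)=C)C1 | intermediate
20 | (1R,3R,4R,6R)-3-(hydroxymethyl)-1-methyl-4-(prop-1-en-2-yl)-7-oxabicyclo[4.1.0]heptan-2-one | O=C1[C@]2(C)O[C@@H]2C[C@@H](C(C)=C)[C@@H]1CO | intermediate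
21 | 4-(1-hydroperoxy-1-methoxyethyl) analogue of 20 (both epimers at the peroxy carbon) | O=C1[C@]2(C)O[C@@H]2C[C@@H](C(C)(OC)OO)[C@@H]1CO | intermediate (not isolated)
22 | (1R,3R,4R,6R)-3-(hydroxymethyl)-4-[(E)-5-hydroxypent-3-en-1-yn-1-yl]-1-methyl-7-oxabicyclo[4.1.0]heptan-2-one (major C4 epimer drawn) | O=C1[C@]2(C)O[C@@H]2C[C@@H](C#C/C=C/CO)[C@@H]1CO | intermediate
23 | (6R,7R)-6,7-epoxy-3-[(E)-3-hydroxyprop-1-en-1-yl]-7-methyl-4a,5,6,7,8,8a-hexahydro-1H-isochromen-8-one (H-4a and H-8a trans) | OC/C=C/C1=C[C@H]2[C@H](CO1)C(=O)[C@]3(C)O[C@@H]3C2 | intermediate (not isolated)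
24 | (6R,7R)-6,7-epoxy-3-[(E)-3-hydroxyprop-1-en-1-yl]-7-methyl-6,7-dihydro-1H-isochromen-8(5H)-one | OC/C=C/C1=CC2=C(CO1)C(=O)[C@]3(C)O[C@@H]3C2 | intermediate (not isolated)
25 | (E)-3-[(6R,7R)-6,7-epoxy-7-methyl-8-oxo-5,6,7,8-tetrahydro-1H-isochromen-3-yl]prop-2-enal | O=C/C=C/C1=CC2=C(CO1)C(=O)[C@]3(C)O[C@@H]3C2 | intermediate
26 | (6S,7S)-6-chloro-7-methyl-8-oxo-3-[(E)-3-oxoprop-1-en-1-yl]-5,6,7,8-tetrahydro-1H-isochromen-7-yl 2,4-bis(tert-butyldimethylsilyloxy)-6-methylbenzoate (Cl trans to the ester) | O=C/C=C/C1=CC2=C(CO1)C(=O)[C@](C)(OC(=O)c1c(C)cc(O[Si](C)(C)C(C)(C)C)cc1O[Si](C)(C)C(C)(C)C)[C@@H](Cl)C2 | intermediate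
27 | (6R,7R)-7-hydroxy-7-methyl-8-oxo-3-[(E)-3-oxoprop-1-en-1-yl]-5,6,7,8-tetrahydro-1H-isochromen-6-yl 2,4-bis(tert-butyldimethylsilyloxy)-6-methylbenzoate (6-ester cis to 7-OH) | O=C/C=C/C1=CC2=C(CO1)C(=O)[C@](C)(O)[C@H](OC(=O)c1c(C)cc(O[Si](C)(C)C(C)(C)C)cc1O[Si](C)(C)C(C)(C)C)C2 | intermediate
28 | tetrakis(tert-butyldimethylsilyl) ether of the target (all four phenols silylated; 5Z,E-triene linker) | CC(=O)OC/C=C/C1=CC2=C(CO1)C(=O)[C@@](C)(OC(=O)c1c(C)cc(O[Si](C)(C)C(C)(C)C)cc1O[Si](C)(C)C(C)(C)C)C(=O)/C2=C\C=C\C1=CC2=C(CO1)C(=O)[C@](C)(O)[C@H](OC(=O)c1c(C)cc(O[Si](C)(C)C(C)(C)C)cc1O[Si](C)(C)C(C)(C)C)C2 | intermediate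
29 | CNP0283591.2 | CC(=O)OC/C=C/C1=CC2=C(CO1)C(=O)[C@@](C)(OC(=O)c1c(C)cc(O)cc1O)C(=O)/C2=C\C=C\C1=CC2=C(CO1)C(=O)[C@](C)(O)[C@H](OC(=O)c1c(C)cc(O)cc1O)C2 | target

**Totals**
Total step count: 18. Longest linear sequence: 8 steps (5, 6, 7, 8, 9, 10, 17, 18).

**Three steps most likely to fail** (steps 13–15 repeat steps 7–9 in the mirror-image series and share their risks; the fallbacks are written for the left-hand series)

Step 7, the new blue-light dealkenylative alkynylation. The photoreduction of the hydroperoxide may be slow, or the ring radical may be quenched by hydrogen transfer from the Hantzsch ester. The fallback uses known polar chemistry, sets out from epoxide 9 and comes back at 14. Ozonolysis of 9 in methanol followed by Cu(OAc)2/FeSO4 (dehydrogenative fragmentation of the methoxy hydroperoxide) gives (1S,6S)-1-methyl-7-oxabicyclo[4.1.0]hept-3-en-2-one F1. Alcohol 1 is silylated (TBSCl, imidazole) to tert-butyldimethyl[(E)-pent-2-en-4-yn-1-yloxy]silane F2. Its dimethylalkynylalane (n-BuLi, then Me2AlCl) is added 1,4 to F1 under Ni(acac)2/DIBAL-H catalysis, and the aluminium enolate is trapped with formaldehyde to give the silyl ether analogue of 12 F3. The conditions of step 8 convert this into the silyl ether analogue of 14 F4. HF·pyridine frees the allylic alcohol analogue of 14 F5, and Ac2O/pyridine returns to 14.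

Step 8, the gold cyclisation and DDQ dehydrogenation. The flexible alkynol may close 5-exo, or the ketone oxygen may cyclise to a furan. The fallback sets out from 12 and comes back at 14. Dess–Martin oxidation of the primary alcohol gives the 3-formyl ketone F6 (mainly its hydroxymethylene enol). DDQ in dioxane dehydrogenates it to the 2-formyl-3-alkynyl enone F7, the classical dehydrogenation of 2-formyl ketones. NaBH(OAc)3 reduces only the aldehyde, giving the hydroxymethyl ynenone F8. Catalytic AgOTf then closes the pyran by 6-endo oxa-Michael addition to the ynenone δ-carbon, where 5-exo attack is electronically disfavoured, and this returns to 14.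

Step 9, the acyl chloride opening of the epoxide. The hindered aroyl chloride may react sluggishly, or the Lewis acid may trigger β-elimination of the epoxide towards the o-quinol. The fallback sets out from 14 and comes back at 17, bypassing 15 and 16. Kornblum-type oxidative opening of the epoxide (DMSO, TMSOTf, −78 → 0 °C; then i-Pr2NEt) gives the (7S)-7-hydroxy-6,8-dione F9. Acylation with 7 (Et3N, DMAP, CH2Cl2) returns to 17; O-acylation of the C6 enol followed by O→O acyl shift to the neighbouring tertiary oxygen is the expected pathway.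

**Further compounds**
F1 | step 7 | (1S,6S)-1-methyl-7-oxabicyclo[4.1.0]hept-3-en-2-one | O=C1[C@@]2(C)O[C@H]2CC=C1
F2 | step 7 | tert-butyldimethyl[(E)-pent-2-en-4-yn-1-yloxy]silane | C#C/C=C/CO[Si](C)(C)C(C)(C)C
F3 | step 7 | silyl ether analogue of 12: (1S,3S,4S,6S)-4-[(E)-5-(tert-butyldimethylsilyloxy)pent-3-en-1-yn-1-yl]-3-(hydroxymethyl)-1-methyl-7-oxabicyclo[4.1.0]heptan-2-one | O=C1[C@@]2(C)O[C@H]2C[C@H](C#C/C=C/CO[Si](C)(C)C(C)(C)C)[C@H]1CO
F4 | step 7 | silyl ether analogue of 14: (6S,7S)-3-[(E)-3-(tert-butyldimethylsilyloxy)prop-1-en-1-yl]-6,7-epoxy-7-methyl-6,7-dihydro-1H-isochromen-8(5H)-one | CC(C)(C)[Si](C)(C)OC/C=C/C1=CC2=C(CO1)C(=O)[C@@]3(C)O[C@H]3C2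
F5 | step 7 | allylic alcohol analogue of 14: (6S,7S)-6,7-epoxy-3-[(E)-3-hydroxyprop-1-en-1-yl]-7-methyl-6,7-dihydro-1H-isochromen-8(5H)-one | OC/C=C/C1=CC2=C(CO1)C(=O)[C@@]3(C)O[C@H]3C2
F6 | step 8 | (E)-5-[(1S,4S,6S)-3-formyl-1-methyl-2-oxo-7-oxabicyclo[4.1.0]heptan-4-yl]pent-2-en-4-yn-1-yl acetate | O=C1[C@@]2(C)O[C@H]2C[C@H](C#C/C=C/COC(C)=O)C1C=O
F7 | step 8 | (E)-5-[(1S,6S)-3-formyl-1-methyl-2-oxo-7-oxabicyclo[4.1.0]hept-3-en-4-yl]pent-2-en-4-yn-1-yl acetate | O=C1[C@@]2(C)O[C@H]2CC(C#C/C=C/COC(C)=O)=C1C=O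
F8 | step 8 | (E)-5-[(1S,6S)-3-(hydroxymethyl)-1-methyl-2-oxo-7-oxabicyclo[4.1.0]hept-3-en-4-yl]pent-2-en-4-yn-1-yl acetate | O=C1[C@@]2(C)O[C@H]2CC(C#C/C=C/COC(C)=O)=C1CO
F9 | step 9 | (E)-3-[(7S)-7-hydroxy-7-methyl-6,8-dioxo-5,6,7,8-tetrahydro-1H-isochromen-3-yl]prop-2-en-1-yl acetate | CC(=O)OC/C=C/C1=CC2=C(CO1)C(=O)[C@@](C)(O)C(=O)C2
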